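**Plan**

Numbering: C1=C2 methylidene, C3–C7 oxoalkyl chain, C8 (bears the acid C9), C10, C11–C12 (CH2CHO), C13 (formyl), C14=C15, C16=C17, C18 (CMe2).
Feature: the ring O–C15–C16=C17–C18, with its gem-dimethyl carbon C18, is a prenyl group on ketone carbon C15 that has been closed through the enol oxygen and dehydrogenated. Cutting O–C18 and saturating C16–C17 therefore leads back to an enolised prenyl β-ketoaldehyde.
Further cuts: C14–C15 (acylation of the C13 aldehyde enamine), C8–C10 (ester-enolate Claisen rearrangement), the ester C9–O bond, and C2–C3 (Grignard reagent plus diketene).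
Forward: the chain is joined in the order C2–C3, C8–C10, C14–C15; the only ring closes third from last, by selenium-induced 5-endo cycloetherification and selenoxide elimination.
Stereochemistry: one catalytic transfer hydrogenation sets an (S)-carbinol; the chair Claisen rearrangement relays it to C10 and C8 together; the former carbinol carbon ends in a propenyl group that is trimmed by ethenolysis.

Key step: step 13

Remark: the exocyclic C14=C15 geometry of the target (C10 on the side of the ring oxygen) is taken to be the thermodynamically preferred one of this push–pull alkene, so that acid-catalysed equilibration leads to it.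

**Step 1**
Reactants: 1 2-(3-chloropropyl)-2-methyl-1,3-dioxolane; 2 diketene (4-methylideneoxetan-2-one)
Product: 4 3-methylidene-6-(2-methyl-1,3-dioxolan-2-yl)hexanoic acid, via Grignard reagent 3 (not isolated)
Conditions: Mg, I2 (cat.), THF, 50 °C; then 2, NiCl2 (5 mol%), THF, −20 → 0 °C; cold 0.5 M HCl to pH 3–4
Reagents that add atoms: none
Why: Nickel-catalysed cross-coupling of an alkyl Grignard reagent at the vinylic C–O bond of diketene is a known route to 3-methylidene alkanoic acids, and the ketal-bearing Grignard reagent is a standard, stable reagent.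

**Step 2**
Reactants: 5 4,4-diethoxybut-1-yne; 6 N-methoxy-N-methylacetamide
Product: 8 6,6-diethoxyhex-3-yn-2-one, via lithium acetylide 7 (not isolated)
Conditions: n-BuLi, THF, −78 °C; then 6, −78 → 0 °C; aq. NH4Cl
Reagents that add atoms: none
Why: Weinreb ketone synthesis, in which the chelated tetrahedral adduct of the lithium acetylide survives until work-up, so the reaction should stop at the ynone.

**Step 3**
Reactants: 8 6,6-diethoxyhex-3-yn-2-one
Product: 9 (2S)-6,6-diethoxyhex-3-yn-2-ol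
Conditions: RuCl[(S,S)-TsDPEN](p-cymene) (1 mol%), i-PrOH, 25 °C
Reagents that add atoms: none
Why: Noyori asymmetric transfer hydrogenation of alkynyl methyl ketones is highly enantioselective, and the (S,S)-catalyst should deliver hydride to the face that gives the (S)-carbinol, the single source of absolute configuration in the route.

**Step 4**
Reactants: 9 (2S)-6,6-diethoxyhex-3-yn-2-ol
Product: 10 (2S,3E)-6,6-diethoxyhex-3-en-2-ol
Conditions: LiAlH4, THF, 0 → 25 °C; H2O, aq. NaOH work-up
Reagents that add atoms: none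
Why: Hydroxyl-directed anti-hydroalumination of a propargylic alcohol should give only the (E)-allylic alcohol and leaves the carbinol centre untouched.

**Step 5**
Reactants: 4 3-methylidene-6-(2-methyl-1,3-dioxolan-2-yl)hexanoic acid; 10 (2S,3E)-6,6-diethoxyhex-3-en-2-ol
Product: 11 (2S,3E)-6,6-diethoxyhex-3-en-2-yl 3-methylidene-6-(2-methyl-1,3-dioxolan-2-yl)hexanoate
Conditions: DCC, DMAP (5 mol%), CH2Cl2, −10 → 0 °C
Reagents that add atoms: none
Why: Steglich esterification acylates the secondary allylic alcohol with retention at the carbinol carbon, and the low temperature and small amount of DMAP should keep the methylidene group out of conjugation.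

**Step 6**
Reactants: 11 (2S,3E)-6,6-diethoxyhex-3-en-2-yl 3-methylidene-6-(2-methyl-1,3-dioxolan-2-yl)hexanoate
Product: 15 (2R,3R,4E)-3-(2,2-diethoxyethyl)-2-[5-(2-methyl-1,3-dioxolan-2-yl)pent-1-en-2-yl]hex-4-enoic acid, via lithium enolate 12 (not isolated), via silyl ketene acetal 13 (not isolated), via trimethylsilyl ester 14 (not isolated)
Conditions: LiN(i-Pr)2, THF/DMPU (4:1), −78 °C; Me3SiCl; −78 → 25 °C; aq. citric acid
Reagents that add atoms: none
Why: Ireland–Claisen rearrangement of an ester dienolate at its α-carbon, through a chair transition state in which the methyl group on the (S)-carbinol carbon, the substituent of the (E)-alkene and the alkenyl group of the ketene acetal (cis to OSi, the geometry expected in the dipolar solvent mixture) are all equatorial, so the carbinol configuration should be relayed to C10 and C8 together as the C8–C10 bond forms.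

**Step 7**
Reactants: 15 (2R,3R,4E)-3-(2,2-diethoxyethyl)-2-[5-(2-methyl-1,3-dioxolan-2-yl)pent-1-en-2-yl]hex-4-enoic acid
Product: 16 2-(trimethylsilyl)ethyl (2R,3R,4E)-3-(2,2-diethoxyethyl)-2-[5-(2-methyl-1,3-dioxolan-2-yl)pent-1-en-2-yl]hex-4-enoate
Conditions: Me3SiCH2CH2OH, PPh3, DIAD, THF, 0 → 25 °C
Reagents that add atoms: 2-(trimethylsilyl)ethanol, C[Si](C)(C)CCO
Why: Mitsunobu esterification activates the alcohol and not the acid, so C8, which is α to the carboxyl group and allylic, never passes through an acyl-activated species that could epimerise or conjugate.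

**Step 8**
Reactants: 16 2-(trimethylsilyl)ethyl (2R,3R,4E)-3-(2,2-diethoxyethyl)-2-[5-(2-methyl-1,3-dioxolan-2-yl)pent-1-en-2-yl]hex-4-enoate
Product: 17 2-(trimethylsilyl)ethyl (2R,3R)-3-(2,2-diethoxyethyl)-2-[5-(2-methyl-1,3-dioxolan-2-yl)pent-1-en-2-yl]pent-4-enoate
Conditions: second-generation Hoveyda–Grubbs catalyst (5 mol%), C2H4 (1 atm), CH2Cl2, 40 °C
Reagents that add atoms: ethene, C=C
Why: Ethenolysis (cross-metathesis with ethene) should trim the 1,2-disubstituted propenyl group to a vinyl group with loss of propene, while the 1,1-disubstituted C1=C2 alkene only undergoes degenerate exchange.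

**Step 9**
Reactants: 17 2-(trimethylsilyl)ethyl (2R,3R)-3-(2,2-diethoxyethyl)-2-[5-(2-methyl-1,3-dioxolan-2-yl)pent-1-en-2-yl]pent-4-enoate
Product: 19 2-(trimethylsilyl)ethyl (2R,3S)-3-(2,2-diethoxyethyl)-5-hydroxy-2-[5-(2-methyl-1,3-dioxolan-2-yl)pent-1-en-2-yl]pentanoate, via trialkylborane 18 (not isolated)
Conditions: disiamylborane (from BH3·THF, 2-methylbut-2-ene), THF, 0 °C; then 30% H2O2, 3 M NaOH, 0 °C
Reagents that add atoms: hydrogen peroxide, OO
Why: Brown hydroboration–oxidation with a bulky dialkylborane should place boron on the terminal carbon of the monosubstituted vinyl group much faster than on the hindered 1,1-disubstituted alkene, giving the primary alcohol at C13.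

**Step 10**
Reactants: 19 2-(trimethylsilyl)ethyl (2R,3S)-3-(2,2-diethoxyethyl)-5-hydroxy-2-[5-(2-methyl-1,3-dioxolan-2-yl)pent-1-en-2-yl]pentanoate
Product: 20 2-(trimethylsilyl)ethyl (2R,3S)-3-(2,2-diethoxyethyl)-5-oxo-2-[5-(2-methyl-1,3-dioxolan-2-yl)pent-1-en-2-yl]pentanoate
Conditions: Dess–Martin periodinane, NaHCO3, CH2Cl2, 0 → 25 °C
Reagents that add atoms: none
Why: Dess–Martin oxidation converts the primary alcohol into the aldehyde under buffered conditions that leave the acetal, the ketal and the C8 centre alone.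

**Step 11**
Reactants: 21 4-methylpent-3-enoic acid
Product: 22 4-methylpent-3-enoyl chloride
Conditions: 1-chloro-N,N,2-trimethylprop-1-en-1-amine, CH2Cl2, 0 → 25 °C; used directly
Reagents that add atoms: 1-chloro-N,N,2-trimethylprop-1-en-1-amine, CC(C)=C(Cl)N(C)C
Why: Acid chloride formation with an α-chloroenamine is neutral, so no HCl is available to add to the trisubstituted alkene or to move it into conjugation.

**Step 12**
Reactants: 20 2-(trimethylsilyl)ethyl (2R,3S)-3-(2,2-diethoxyethyl)-5-oxo-2-[5-(2-methyl-1,3-dioxolan-2-yl)pent-1-en-2-yl]pentanoate; 22 4-methylpent-3-enoyl chloride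
Product: 25 2-(trimethylsilyl)ethyl (2R,3S,4Z)-3-(2,2-diethoxyethyl)-4-(hydroxymethylidene)-8-methyl-5-oxo-2-[5-(2-methyl-1,3-dioxolan-2-yl)pent-1-en-2-yl]non-7-enoate, via enamine 23 (not isolated), via acyl enamine 24 (not isolated)
Conditions: pyrrolidine, 4 Å MS, CH2Cl2, 25 °C; then 22, Et3N, CH2Cl2, −20 → 0 °C; then AcOH/NaOAc buffer (pH 5), THF/H2O, 25 °C
Reagents that add atoms: water, O
Why: Stork enamine acylation: the enamine forms only at the C13 aldehyde, C-acylation therefore occurs only at C14 without any strong base near the acidic C8–H, and buffered hydrolysis of the vinylogous amide should release the chelated enol of the β-ketoaldehyde.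

**Step 13**
Reactants: 25 2-(trimethylsilyl)ethyl (2R,3S,4Z)-3-(2,2-diethoxyethyl)-4-(hydroxymethylidene)-8-methyl-5-oxo-2-[5-(2-methyl-1,3-dioxolan-2-yl)pent-1-en-2-yl]non-7-enoate
Product: 28 2-(trimethylsilyl)ethyl (2R,3S,4E)-3-(2,2-diethoxyethyl)-4-(5,5-dimethylfuran-2(5H)-ylidene)-5-oxo-2-[5-(2-methyl-1,3-dioxolan-2-yl)pent-1-en-2-yl]pentanoate, via cyclic selenide 26 (not isolated), via selenoxide 27 (not isolated)
Conditions: PhSeCl, CH2Cl2, −78 °C; then pyridine, 30% H2O2, 0 → 25 °C
Reagents that add atoms: none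
Why: PhSeCl should form a seleniranium ion on the electron-rich C17=C18 alkene, which the C15 oxygen of the enolised β-ketoaldehyde opens at the tertiary carbon C18; loss of the enol proton then gives the formyl-substituted cyclic enol ether 26. Oxidation to selenoxide 27 and syn-elimination can only run towards C16, because C18 carries no hydrogen, and this installs the C16=C17 double bond. The closest known reactions are the phenylselenoetherification of alkenyl 1,3-dicarbonyl compounds to cyclic enol ethers and the selenolactonisation–selenoxide elimination of β,γ-unsaturated acids to butenolides. The single ring closes in the 5-endo-trig mode with Markovnikov orientation; the alternative closure through the C13 oxygen would need either attack at the secondary carbon C17 or a seven-membered ring. No lasting stereocentre is formed: C17 of 26 is transient, and the push–pull C14=C15 bond is expected to settle, by reversible protonation at the formyl oxygen, in the geometry with C10 next to the ring oxygen. The step needs selenium to end on C17=C18 and not on C14 or C1=C2; this should be secured because the prenyl alkene is the most nucleophilic π-bond and the only one with a nucleophile placed for irreversible capture, while selenium on the crowded C14 or on C1=C2 is returned by chloride.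

**Step 14**
Reactants: 28 2-(trimethylsilyl)ethyl (2R,3S,4E)-3-(2,2-diethoxyethyl)-4-(5,5-dimethylfuran-2(5H)-ylidene)-5-oxo-2-[5-(2-methyl-1,3-dioxolan-2-yl)pent-1-en-2-yl]pentanoate
Product: 29 (2R,3S,4E)-3-(2,2-diethoxyethyl)-4-(5,5-dimethylfuran-2(5H)-ylidene)-2-[5-(2-methyl-1,3-dioxolan-2-yl)pent-1-en-2-yl]-5-oxopentanoic acid
Conditions: Bu4NF, AcOH (1:1), THF, 25 °C
Reagents that add atoms: none
Why: Fluoride-induced fragmentation of the 2-(trimethylsilyl)ethyl ester (attack at silicon, loss of ethene) should free the acid under buffered conditions that spare the vinylogous ester, the acetal and the ketal and do not epimerise C8.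

**Step 15**
Reactants: 29 (2R,3S,4E)-3-(2,2-diethoxyethyl)-4-(5,5-dimethylfuran-2(5H)-ylidene)-2-[5-(2-methyl-1,3-dioxolan-2-yl)pent-1-en-2-yl]-5-oxopentanoic acid
Product: 30 (2R,3S,4E)-4-(5,5-dimethylfuran-2(5H)-ylidene)-5-oxo-2-(6-oxohept-1-en-2-yl)-3-(2-oxoethyl)pentanoic acid (CNP0150297.1)
Conditions: AcOH/THF/H2O (3:1:1), 40 °C
Reagents that add atoms: water, O
Why: Mild acid-catalysed hydrolysis should remove the diethyl acetal and the dioxolane while the less basic vinylogous formyl ester survives, and the same conditions allow the C14=C15 geometry to equilibrate to that of the target.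

**Compound list**

1 | 2-(3-chloropropyl)-2-methyl-1,3-dioxolane | CC1(CCCCl)OCCO1 | starting material
2 | diketene (4-methylideneoxetan-2-one) | C=C1CC(=O)O1 | starting material
3 | [3-(2-methyl-1,3-dioxolan-2-yl)propyl]magnesium chloride | CC1(CCC[Mg]Cl)OCCO1 | intermediate
4 | 3-methylidene-6-(2-methyl-1,3-dioxolan-2-yl)hexanoic acid | C=C(CC(=O)O)CCCC1(C)OCCO1 | intermediate
5 | 4,4-diethoxybut-1-yne | C#CCC(OCC)OCC | starting material
6 | N-methoxy-N-methylacetamide | CC(=O)N(C)OC | starting material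
7 | (4,4-diethoxybut-1-yn-1-yl)lithium | [Li]C#CCC(OCC)OCC | intermediate
8 | 6,6-diethoxyhex-3-yn-2-one | CC(=O)C#CCC(OCC)OCC | intermediate
9 | (2S)-6,6-diethoxyhex-3-yn-2-ol | C[C@H](O)C#CCC(OCC)OCC | intermediate
10 | (2S,3E)-6,6-diethoxyhex-3-en-2-ol | C[C@H](O)/C=C/CC(OCC)OCC | intermediate
11 | (2S,3E)-6,6-diethoxyhex-3-en-2-yl 3-methylidene-6-(2-methyl-1,3-dioxolan-2-yl)hexanoate | C=C(CCCC1(C)OCCO1)CC(=O)O[C@@H](C)/C=C/CC(OCC)OCC | intermediate
12 | lithium enolate of 11, alkenyl group cis to OLi | C=C(CCCC1(C)OCCO1)/C=C(\O[Li])O[C@@H](C)/C=C/CC(OCC)OCC | intermediate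
13 | trimethylsilyl ketene acetal of 11, (1Z), alkenyl group cis to OSiMe3 | C=C(CCCC1(C)OCCO1)/C=C(\O[Si](C)(C)C)O[C@@H](C)/C=C/CC(OCC)OCC | intermediate
14 | trimethylsilyl (2R,3R,4E)-3-(2,2-diethoxyethyl)-2-[5-(2-methyl-1,3-dioxolan-2-yl)pent-1-en-2-yl]hex-4-enoate | C=C(CCCC1(C)OCCO1)[C@H](C(=O)O[Si](C)(C)C)[C@H](CC(OCC)OCC)/C=C/C | intermediate
15 | (2R,3R,4E)-3-(2,2-diethoxyethyl)-2-[5-(2-methyl-1,3-dioxolan-2-yl)pent-1-en-2-yl]hex-4-enoic acid | C=C(CCCC1(C)OCCO1)[C@H](C(=O)O)[C@H](CC(OCC)OCC)/C=C/C | intermediate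
16 | 2-(trimethylsilyl)ethyl (2R,3R,4E)-3-(2,2-diethoxyethyl)-2-[5-(2-methyl-1,3-dioxolan-2-yl)pent-1-en-2-yl]hex-4-enoate | C=C(CCCC1(C)OCCO1)[C@H](C(=O)OCC[Si](C)(C)C)[C@H](CC(OCC)OCC)/C=C/C | intermediate
17 | 2-(trimethylsilyl)ethyl (2R,3R)-3-(2,2-diethoxyethyl)-2-[5-(2-methyl-1,3-dioxolan-2-yl)pent-1-en-2-yl]pent-4-enoate | C=C(CCCC1(C)OCCO1)[C@H](C(=O)OCC[Si](C)(C)C)[C@H](CC(OCC)OCC)C=C | intermediate
18 | 2-(trimethylsilyl)ethyl (2R,3S)-5-[bis(3-methylbutan-2-yl)boranyl]-3-(2,2-diethoxyethyl)-2-[5-(2-methyl-1,3-dioxolan-2-yl)pent-1-en-2-yl]pentanoate | C=C(CCCC1(C)OCCO1)[C@H](C(=O)OCC[Si](C)(C)C)[C@H](CC(OCC)OCC)CCB(C(C)C(C)C)C(C)C(C)C | intermediate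
19 | 2-(trimethylsilyl)ethyl (2R,3S)-3-(2,2-diethoxyethyl)-5-hydroxy-2-[5-(2-methyl-1,3-dioxolan-2-yl)pent-1-en-2-yl]pentanoate | C=C(CCCC1(C)OCCO1)[C@H](C(=O)OCC[Si](C)(C)C)[C@H](CC(OCC)OCC)CCO | intermediate
20 | 2-(trimethylsilyl)ethyl (2R,3S)-3-(2,2-diethoxyethyl)-5-oxo-2-[5-(2-methyl-1,3-dioxolan-2-yl)pent-1-en-2-yl]pentanoate | C=C(CCCC1(C)OCCO1)[C@H](C(=O)OCC[Si](C)(C)C)[C@H](CC(OCC)OCC)CC=O | intermediate
21 | 4-methylpent-3-enoic acid | CC(C)=CCC(=O)O | starting material
22 | 4-methylpent-3-enoyl chloride | CC(C)=CCC(=O)Cl | intermediate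
23 | 2-(trimethylsilyl)ethyl (2R,3R,4E)-3-(2,2-diethoxyethyl)-2-[5-(2-methyl-1,3-dioxolan-2-yl)pent-1-en-2-yl]-5-(pyrrolidin-1-yl)pent-4-enoate | C=C(CCCC1(C)OCCO1)[C@H](C(=O)OCC[Si](C)(C)C)[C@H](CC(OCC)OCC)/C=C/N2CCCC2 | intermediate
24 | 2-(trimethylsilyl)ethyl (2R,3S)-3-(2,2-diethoxyethyl)-8-methyl-5-oxo-2-[5-(2-methyl-1,3-dioxolan-2-yl)pent-1-en-2-yl]-4-(pyrrolidin-1-ylmethylidene)non-7-enoate (alkene geometry not fixed) | C=C(CCCC1(C)OCCO1)[C@H](C(=O)OCC[Si](C)(C)C)[C@H](CC(OCC)OCC)C(=CN2CCCC2)C(=O)CC=C(C)C | intermediate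
25 | 2-(trimethylsilyl)ethyl (2R,3S,4Z)-3-(2,2-diethoxyethyl)-4-(hydroxymethylidene)-8-methyl-5-oxo-2-[5-(2-methyl-1,3-dioxolan-2-yl)pent-1-en-2-yl]non-7-enoate | C=C(CCCC1(C)OCCO1)[C@H](C(=O)OCC[Si](C)(C)C)[C@H](CC(OCC)OCC)/C(=C/O)C(=O)CC=C(C)C | intermediate
26 | 2-(trimethylsilyl)ethyl (2R,3S)-3-(2,2-diethoxyethyl)-4-[5,5-dimethyl-4-(phenylselanyl)oxolan-2-ylidene]-5-oxo-2-[5-(2-methyl-1,3-dioxolan-2-yl)pent-1-en-2-yl]pentanoate (both epimers at the selenium-bearing carbon, alkene geometry not fixed) | C=C(CCCC1(C)OCCO1)[C@H](C(=O)OCC[Si](C)(C)C)[C@H](CC(OCC)OCC)C(C=O)=C2CC([Se]c3ccccc3)C(C)(C)O2 | intermediate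
27 | 2-(trimethylsilyl)ethyl (2R,3S)-3-(2,2-diethoxyethyl)-4-[5,5-dimethyl-4-(phenylseleninyl)oxolan-2-ylidene]-5-oxo-2-[5-(2-methyl-1,3-dioxolan-2-yl)pent-1-en-2-yl]pentanoate (stereoisomer mixture) | C=C(CCCC1(C)OCCO1)[C@H](C(=O)OCC[Si](C)(C)C)[C@H](CC(OCC)OCC)C(C=O)=C2CC([Se](=O)c3ccccc3)C(C)(C)O2 | intermediate
28 | 2-(trimethylsilyl)ethyl (2R,3S,4E)-3-(2,2-diethoxyethyl)-4-(5,5-dimethylfuran-2(5H)-ylidene)-5-oxo-2-[5-(2-methyl-1,3-dioxolan-2-yl)pent-1-en-2-yl]pentanoate | C=C(CCCC1(C)OCCO1)[C@H](C(=O)OCC[Si](C)(C)C)[C@H](CC(OCC)OCC)/C(C=O)=C2/C=CC(C)(C)O2 | intermediate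
29 | (2R,3S,4E)-3-(2,2-diethoxyethyl)-4-(5,5-dimethylfuran-2(5H)-ylidene)-2-[5-(2-methyl-1,3-dioxolan-2-yl)pent-1-en-2-yl]-5-oxopentanoic acid | C=C(CCCC1(C)OCCO1)[C@H](C(=O)O)[C@H](CC(OCC)OCC)/C(C=O)=C2/C=CC(C)(C)O2 | intermediate
30 | (2R,3S,4E)-4-(5,5-dimethylfuran-2(5H)-ylidene)-5-oxo-2-(6-oxohept-1-en-2-yl)-3-(2-oxoethyl)pentanoic acid (CNP0150297.1) | C=C(CCCC(C)=O)[C@H](C(=O)O)[C@H](CC=O)/C(C=O)=C1/C=CC(C)(C)O1 | target

**Step count and risks**

Total step count: 15. Longest linear sequence: 13 steps (from 5 through steps 2–10 and 12–15).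

Steps most likely to fail:

1. Step 12 (C-acylation of the enamine). What may go wrong: the acid chloride may lose HCl to a vinylketene that oligomerises or cycloadds. Acylation may also occur on nitrogen, the β,γ-double bond of the new ketone may drift into conjugation, and the 2-substituted β-ketoaldehyde may deformylate during hydrolysis. Fallback: build the 1,3-dicarbonyl unit as an isoxazole. Setting out from aldehyde 20 (as its enamine 23), cycloaddition with the nitrile oxide generated in situ (PhNCO, Et3N) from 4-methyl-1-nitropent-3-ene F1, itself made from 5-bromo-2-methylpent-2-ene and NaNO2, followed by loss of pyrrolidine, should give 2-(trimethylsilyl)ethyl (2R,3S)-5,5-diethoxy-3-[3-(3-methylbut-2-en-1-yl)-1,2-oxazol-4-yl]-2-[5-(2-methyl-1,3-dioxolan-2-yl)pent-1-en-2-yl]pentanoate F2. Reductive N–O cleavage with Mo(CO)6 in wet MeCN should then give 2-(trimethylsilyl)ethyl (2R,3S,4Z)-5-amino-3-(2,2-diethoxyethyl)-4-formyl-8-methyl-2-[5-(2-methyl-1,3-dioxolan-2-yl)pent-1-en-2-yl]nona-4,7-dienoate F3, and buffered aqueous acid hydrolysis of this vinylogous amide comes back to the route at enol 25.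

2. Step 13 (selenocyclisation and elimination). What may go wrong: selenium may be transferred to the enol carbon C14 or to the C1=C2 alkene faster than the 5-endo closure drains the equilibrium. The HCl formed may start acetal exchange with the enol hydroxyl, PhSeOH may add back during the elimination, or the less stable C14=C15 geometry may persist. Fallback: halocyclisation followed by base-induced elimination, with no oxidation stage. Setting out from 25, I2 and NaHCO3 in MeCN at 0 °C should give 2-(trimethylsilyl)ethyl (2R,3S)-3-(2,2-diethoxyethyl)-4-(4-iodo-5,5-dimethyloxolan-2-ylidene)-5-oxo-2-[5-(2-methyl-1,3-dioxolan-2-yl)pent-1-en-2-yl]pentanoate F4 by the same 5-endo closure, and DBU in toluene should remove HI towards C16 and come back to the route at 28.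

3. Step 6 (Ireland–Claisen rearrangement). What may go wrong: the ketene acetal may form as a mixture of geometries, or mainly with the alkenyl group cis to the allyloxy oxygen, which would erode or invert the configuration at C8 relative to C10. Fallback: pair the opposite alkene geometry with that enolate geometry. Setting out from ynone 8, transfer hydrogenation with RuCl[(R,R)-TsDPEN](p-cymene) should give (2R)-6,6-diethoxyhex-3-yn-2-ol F5, and semihydrogenation over Pd/CaCO3 poisoned with Pb(OAc)2 and quinoline should give (2R,3Z)-6,6-diethoxyhex-3-en-2-ol F6. Esterification with acid 4 as in step 5 should give (2R,3Z)-6,6-diethoxyhex-3-en-2-yl 3-methylidene-6-(2-methyl-1,3-dioxolan-2-yl)hexanoate F7. Enolisation with LiN(i-Pr)2 in THF without DMPU, silylation and warming should then pass through the chair in which the alkenyl group and the (Z)-alkene substituent are both axial and the methyl group equatorial, and come back to the route at acid 15.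

**Further compounds**

F1 | step 12 | 4-methyl-1-nitropent-3-ene | CC(C)=CCC[N+](=O)[O-]
F2 | step 12 | 2-(trimethylsilyl)ethyl (2R,3S)-5,5-diethoxy-3-[3-(3-methylbut-2-en-1-yl)-1,2-oxazol-4-yl]-2-[5-(2-methyl-1,3-dioxolan-2-yl)pent-1-en-2-yl]pentanoate | C=C(CCCC1(C)OCCO1)[C@H](C(=O)OCC[Si](C)(C)C)[C@H](CC(OCC)OCC)c2conc2CC=C(C)C
F3 | step 12 | 2-(trimethylsilyl)ethyl (2R,3S,4Z)-5-amino-3-(2,2-diethoxyethyl)-4-formyl-8-methyl-2-[5-(2-methyl-1,3-dioxolan-2-yl)pent-1-en-2-yl]nona-4,7-dienoate | C=C(CCCC1(C)OCCO1)[C@H](C(=O)OCC[Si](C)(C)C)[C@H](CC(OCC)OCC)/C(C=O)=C(/N)CC=C(C)C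
F4 | step 13 | 2-(trimethylsilyl)ethyl (2R,3S)-3-(2,2-diethoxyethyl)-4-(4-iodo-5,5-dimethyloxolan-2-ylidene)-5-oxo-2-[5-(2-methyl-1,3-dioxolan-2-yl)pent-1-en-2-yl]pentanoate | C=C(CCCC1(C)OCCO1)[C@H](C(=O)OCC[Si](C)(C)C)[C@H](CC(OCC)OCC)C(C=O)=C2CC(I)C(C)(C)O2
F5 | step 6 | (2R)-6,6-diethoxyhex-3-yn-2-ol | C[C@@H](O)C#CCC(OCC)OCC
F6 | step 6 | (2R,3Z)-6,6-diethoxyhex-3-en-2-ol | C[C@@H](O)/C=C\CC(OCC)OCC
F7 | step 6 | (2R,3Z)-6,6-diethoxyhex-3-en-2-yl 3-methylidene-6-(2-methyl-1,3-dioxolan-2-yl)hexanoate | C=C(CCCC1(C)OCCO1)CC(=O)O[C@H](C)/C=C\CC(OCC)OCC
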